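**Plan**
Ring A (C1 ethano bridge, C2 benzyl, C3 OMe, C4 benzyl, C5 OH, C6 H) is a resorcinol with its oxygens 1,3 on C3 and C5. C5 can therefore come from a ketone, C3 from an ester and C6–C1 from an alkyne, and the retrosynthesis cuts C1–C2 and C3–C4.
This leaves a four-carbon ynone strand C4–C5–C6–C1, which already carries the C4 benzyl group and the bridge to ring B, and a two-carbon benzylmalonate strand C2–C3, whose spare ester leaves on aromatisation.
Earlier cuts are the acyl–alkynyl bond of the ynone, the benzyl–propargyl bond of the bridge and the aryl–CH2 bond on ring B.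
Forward: ring B and the three 4-oxybenzyl rings are bought. Ring B is benzylated at carbon, extended to a butynylarene and acylated. Ring A, the only ring made, then closes in one flask, and C5-O-benzylation, C3-O-methylation and one global hydrogenolysis finish the route.
Stereochemistry: the target has no stereogenic element. The single transient stereocentre (C2 of the blocked dienone) is erased on aromatisation.

Key step: step 10

Remark: bleochrin A is achiral, so the given SMILES defines it fully and no enantioselective step is needed. Ring A locants C1–C6 are used as defined above.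

**Step 1**
Reactants: 1 methyl 2-bromo-5-hydroxybenzoate
Product: 2 methyl 5-(benzyloxy)-2-bromobenzoate
Conditions: BnBr, K2CO3, DMF, rt
Reagents that add atoms: benzyl bromide, BrCc1ccccc1
Why: Williamson etherification of the only acidic OH, under conditions that leave the methyl ester and the aryl bromide untouched.

**Step 2**
Reactants: 2 methyl 5-(benzyloxy)-2-bromobenzoate; 3 4-(benzyloxy)benzyl chloride
Product: 5 methyl 5-(benzyloxy)-2-[4-(benzyloxy)benzyl]benzoate, via benzylic zinc chloride 4 (not isolated)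
Conditions: 3, Zn dust, LiCl, THF, rt; then 2, Pd(OAc)2 (2 mol %), SPhos (4 mol %), THF, rt → 50 °C
Reagents that add atoms: zinc, [Zn] (held only by intermediate 4)
Why: LiCl-assisted zinc insertion into a benzylic chloride followed by Negishi coupling with an ester-activated aryl bromide, the ester oxidation level being chosen because benzylic zinc reagents add to aldehydes but not to esters.

**Step 3**
Reactants: 5 methyl 5-(benzyloxy)-2-[4-(benzyloxy)benzyl]benzoate
Product: 6 {5-(benzyloxy)-2-[4-(benzyloxy)benzyl]phenyl}methanol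
Conditions: LiAlH4, THF, 0 °C; aqueous work-up
Reagents that add atoms: none
Why: Hydride reduction of a benzoate to the benzylic alcohol, to which benzyl ethers and the diarylmethane are inert.

**Step 4**
Reactants: 6 {5-(benzyloxy)-2-[4-(benzyloxy)benzyl]phenyl}methanol
Product: 7 4-(benzyloxy)-1-[4-(benzyloxy)benzyl]-2-(bromomethyl)benzene
Conditions: CBr4, PPh3, CH2Cl2, 0 °C
Reagents that add atoms: carbon tetrabromide, BrC(Br)(Br)Br
Why: Appel bromination works under neutral conditions, which avoids acid-induced Friedel–Crafts closure onto the neighbouring electron-rich benzyl ring.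

**Step 5**
Reactants: 7 4-(benzyloxy)-1-[4-(benzyloxy)benzyl]-2-(bromomethyl)benzene; 8 1-(trimethylsilyl)propyne
Product: 11 4-(benzyloxy)-1-[4-(benzyloxy)benzyl]-2-(but-3-yn-1-yl)benzene, via lithiated silylpropyne 9 (not isolated), via silylated butynylarene 10 (not isolated)
Conditions: 8, n-BuLi, THF, −78 °C; then 7, −78 °C → rt; then MeOH, K2CO3 (cat.), rt
Reagents that add atoms: n-butyllithium, [Li]CCCC (lithium held only by intermediate 9)
Why: SN2 alkylation of lithiated 1-silylpropyne by a benzylic bromide, in which the silyl group directs attack to the propargylic terminus, followed by base-catalysed methanolytic protodesilylation of the alkynylsilane.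

**Step 6**
Reactants: 12 3-(4-hydroxyphenyl)propanoic acid
Product: 13 benzyl 3-[4-(benzyloxy)phenyl]propanoate
Conditions: BnBr (2.2 equiv), K2CO3, DMF, 50 °C
Reagents that add atoms: benzyl bromide (two equivalents), BrCc1ccccc1
Why: Simultaneous Williamson etherification of the phenol and carboxylate O-alkylation, both routine with benzyl bromide and carbonate base.

**Step 7**
Reactants: 13 benzyl 3-[4-(benzyloxy)phenyl]propanoate
Product: 14 3-[4-(benzyloxy)phenyl]-N-methoxy-N-methylpropanamide
Conditions: MeNH(OMe)·HCl, i-PrMgCl, THF, −20 → 0 °C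
Reagents that add atoms: N,O-dimethylhydroxylamine hydrochloride, CNOC.Cl
Why: Direct aminolysis of an ester by the magnesium amide of N,O-dimethylhydroxylamine, the standard ester-to-Weinreb-amide conversion.

**Step 8**
Reactants: 11 4-(benzyloxy)-1-[4-(benzyloxy)benzyl]-2-(but-3-yn-1-yl)benzene; 14 3-[4-(benzyloxy)phenyl]-N-methoxy-N-methylpropanamide
Product: 16 1-[4-(benzyloxy)phenyl]-7-{5-(benzyloxy)-2-[4-(benzyloxy)benzyl]phenyl}hept-4-yn-3-one, via lithium acetylide 15 (not isolated)
Conditions: 11, n-BuLi (1.0 equiv), THF, −78 °C; then 14, −78 → 0 °C; aq. NH4Cl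
Reagents that add atoms: n-butyllithium, [Li]CCCC (lithium held only by intermediate 15)
Why: Weinreb ketone synthesis, in which acylation of a lithium acetylide by an N-methoxy-N-methylamide stops at the ynone, and one equivalent of base removes only the alkyne proton.

**Step 9**
Reactants: 17 dimethyl malonate; 3 4-(benzyloxy)benzyl chloride
Product: 18 dimethyl 2-[4-(benzyloxy)benzyl]malonate
Conditions: 17 (2 equiv), K2CO3, DMF, 50 °C
Reagents that add atoms: none
Why: Malonic ester alkylation with a reactive benzylic chloride, with excess malonate holding back the second alkylation.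

**Step 10**
Reactants: 16 1-[4-(benzyloxy)phenyl]-7-{5-(benzyloxy)-2-[4-(benzyloxy)benzyl]phenyl}hept-4-yn-3-one; 18 dimethyl 2-[4-(benzyloxy)benzyl]malonate
Product: 21 2,4-bis[4-(benzyloxy)benzyl]-5-(2-{5-(benzyloxy)-2-[4-(benzyloxy)benzyl]phenyl}ethyl)benzene-1,3-diol, via Z-enone Michael adduct 19 (not isolated), via blocked cyclohexadienone ester 20 (not isolated)
Conditions: 18 (1.2 equiv), NaOMe (0.2 equiv), degassed MeOH–THF, 0 °C → rt; then NaOMe (4 equiv), reflux, Ar; aq. HCl
Reagents that add atoms: none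
Why: Proposed new method: the enolate of 18 adds to the sp-hybridised, sterically open β-carbon of ynone 16 (C1–C2 bond), and the resulting enone 19 interconverts between E and Z through its γ-dienolate, so the Z form with ketone and malonate on the same side stays available. Its α′-enolate then attacks one of the two equivalent esters through carbon C4 (C3–C4 bond) in a 6-(enolendo)-exo-trig Dieckmann closure, the only ring closure of the step, and delivers ring A as the blocked cyclohexa-2,4-dienone 20. Methoxide adds to the ester left on quaternary C2, and the adduct expels the ring carbon rather than methoxide because that leaving group is an aromatic resorcinolate, so the activating ester departs as dimethyl carbonate. The closest known reaction types are the Michael–Dieckmann synthesis of resorcylates and 5-alkylresorcinols from unsubstituted malonates with enones or ynones and the retro-Claisen loss of dialkyl carbonate from non-enolisable β-keto esters, which have not been joined in one cascade on a 2-substituted malonate. The selectivity needed is C- over O-acylation: only C4 reaches an ester carbonyl through a six-membered carbocycle, and the competing enol lactone cannot become a conjugated 2-pyranone because C2 is quaternary, so it, like the methoxide adducts of 16, is reopened by methoxide and drains into the irreversible aromatisation. No stereocentre survives, since C2 of 20 forms as a racemate and becomes planar in 21, and the substitution pattern of ring A is fixed by which atoms are bonded in 16 and 18 rather than by any regiochemical preference.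

**Step 11**
Reactants: 21 2,4-bis[4-(benzyloxy)benzyl]-5-(2-{5-(benzyloxy)-2-[4-(benzyloxy)benzyl]phenyl}ethyl)benzene-1,3-diol
Product: 22 3-(benzyloxy)-2,6-bis[4-(benzyloxy)benzyl]-5-(2-{5-(benzyloxy)-2-[4-(benzyloxy)benzyl]phenyl}ethyl)phenol
Conditions: BnBr (1.0 equiv), K2CO3, acetone, rt
Reagents that add atoms: benzyl bromide, BrCc1ccccc1
Why: Williamson etherification under steric control with limiting electrophile, because the C5 phenoxide has one ortho substituent whereas the C3 phenoxide is flanked by two benzyl groups.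

**Step 12**
Reactants: 22 3-(benzyloxy)-2,6-bis[4-(benzyloxy)benzyl]-5-(2-{5-(benzyloxy)-2-[4-(benzyloxy)benzyl]phenyl}ethyl)phenol
Product: 23 1-(benzyloxy)-2,4-bis[4-(benzyloxy)benzyl]-5-(2-{5-(benzyloxy)-2-[4-(benzyloxy)benzyl]phenyl}ethyl)-3-methoxybenzene
Conditions: MeI (excess), K2CO3, DMF, 40 °C
Reagents that add atoms: iodomethane, CI
Why: Williamson O-methylation of the one remaining phenol, where the small electrophile in a dipolar aprotic solvent overcomes the di-ortho substitution.

**Step 13**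
Reactants: 23 1-(benzyloxy)-2,4-bis[4-(benzyloxy)benzyl]-5-(2-{5-(benzyloxy)-2-[4-(benzyloxy)benzyl]phenyl}ethyl)-3-methoxybenzene
Product: 24 bleochrin A, 2,4-bis(4-hydroxybenzyl)-5-{2-[5-hydroxy-2-(4-hydroxybenzyl)phenyl]ethyl}-3-methoxyphenol
Conditions: H2 (1 atm), 10% Pd/C, THF–MeOH, rt
Reagents that add atoms: none
Why: Catalytic hydrogenolysis cleaves all five aryl benzyl ethers at the O–CH2Ph bond and leaves the aryl methyl ether, the diarylmethane C–C bonds and the bibenzyl bridge intact.

**Compound list**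
1 | methyl 2-bromo-5-hydroxybenzoate | COC(=O)c1cc(O)ccc1Br | starting material
2 | methyl 5-(benzyloxy)-2-bromobenzoate | COC(=O)c1cc(OCc2ccccc2)ccc1Br | intermediate
3 | 4-(benzyloxy)benzyl chloride | ClCc1ccc(OCc2ccccc2)cc1 | starting material
4 | [4-(benzyloxy)benzyl]zinc chloride (formed in situ) | Cl[Zn]Cc1ccc(OCc2ccccc2)cc1 | intermediate
5 | methyl 5-(benzyloxy)-2-[4-(benzyloxy)benzyl]benzoate | COC(=O)c1cc(OCc2ccccc2)ccc1Cc1ccc(OCc2ccccc2)cc1 | intermediate
6 | {5-(benzyloxy)-2-[4-(benzyloxy)benzyl]phenyl}methanol | OCc1cc(OCc2ccccc2)ccc1Cc1ccc(OCc2ccccc2)cc1 | intermediate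
7 | 4-(benzyloxy)-1-[4-(benzyloxy)benzyl]-2-(bromomethyl)benzene | BrCc1cc(OCc2ccccc2)ccc1Cc1ccc(OCc2ccccc2)cc1 | intermediate
8 | 1-(trimethylsilyl)propyne | CC#C[Si](C)(C)C | starting material
9 | 3-lithio-1-(trimethylsilyl)propyne (formed in situ) | [Li]CC#C[Si](C)(C)C | intermediate
10 | (4-{5-(benzyloxy)-2-[4-(benzyloxy)benzyl]phenyl}but-1-yn-1-yl)trimethylsilane (formed in situ) | C[Si](C)(C)C#CCCc1cc(OCc2ccccc2)ccc1Cc1ccc(OCc2ccccc2)cc1 | intermediate
11 | 4-(benzyloxy)-1-[4-(benzyloxy)benzyl]-2-(but-3-yn-1-yl)benzene | C#CCCc1cc(OCc2ccccc2)ccc1Cc1ccc(OCc2ccccc2)cc1 | intermediate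
12 | 3-(4-hydroxyphenyl)propanoic acid | OC(=O)CCc1ccc(O)cc1 | starting material
13 | benzyl 3-[4-(benzyloxy)phenyl]propanoate | O=C(CCc1ccc(OCc2ccccc2)cc1)OCc1ccccc1 | intermediate
14 | 3-[4-(benzyloxy)phenyl]-N-methoxy-N-methylpropanamide | CON(C)C(=O)CCc1ccc(OCc2ccccc2)cc1 | intermediate
15 | lithium acetylide of 11 (formed in situ) | [Li]C#CCCc1cc(OCc2ccccc2)ccc1Cc1ccc(OCc2ccccc2)cc1 | intermediate
16 | 1-[4-(benzyloxy)phenyl]-7-{5-(benzyloxy)-2-[4-(benzyloxy)benzyl]phenyl}hept-4-yn-3-one | O=C(CCc1ccc(OCc2ccccc2)cc1)C#CCCc1cc(OCc2ccccc2)ccc1Cc1ccc(OCc2ccccc2)cc1 | intermediate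
17 | dimethyl malonate | COC(=O)CC(=O)OC | starting material
18 | dimethyl 2-[4-(benzyloxy)benzyl]malonate | COC(=O)C(Cc1ccc(OCc2ccccc2)cc1)C(=O)OC | intermediate
19 | dimethyl 2-[4-(benzyloxy)benzyl]-2-[(3Z)-7-[4-(benzyloxy)phenyl]-1-{5-(benzyloxy)-2-[4-(benzyloxy)benzyl]phenyl}-5-oxohept-3-en-3-yl]malonate (formed in situ; equilibrates with the E isomer) | COC(=O)C(Cc1ccc(OCc2ccccc2)cc1)(C(=O)OC)/C(CCc1cc(OCc2ccccc2)ccc1Cc1ccc(OCc2ccccc2)cc1)=C\C(=O)CCc1ccc(OCc2ccccc2)cc1 | intermediate
20 | methyl 1,3-bis[4-(benzyloxy)benzyl]-6-(2-{5-(benzyloxy)-2-[4-(benzyloxy)benzyl]phenyl}ethyl)-4-hydroxy-2-oxocyclohexa-3,5-diene-1-carboxylate (formed in situ; racemic at C1 of this name) | COC(=O)C1(Cc2ccc(OCc3ccccc3)cc2)C(=O)C(Cc2ccc(OCc3ccccc3)cc2)=C(O)C=C1CCc1cc(OCc2ccccc2)ccc1Cc1ccc(OCc2ccccc2)cc1 | intermediate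
21 | 2,4-bis[4-(benzyloxy)benzyl]-5-(2-{5-(benzyloxy)-2-[4-(benzyloxy)benzyl]phenyl}ethyl)benzene-1,3-diol | Oc1c(Cc2ccc(OCc3ccccc3)cc2)c(O)cc(CCc2cc(OCc3ccccc3)ccc2Cc2ccc(OCc3ccccc3)cc2)c1Cc1ccc(OCc2ccccc2)cc1 | intermediate
22 | 3-(benzyloxy)-2,6-bis[4-(benzyloxy)benzyl]-5-(2-{5-(benzyloxy)-2-[4-(benzyloxy)benzyl]phenyl}ethyl)phenol | Oc1c(Cc2ccc(OCc3ccccc3)cc2)c(OCc2ccccc2)cc(CCc2cc(OCc3ccccc3)ccc2Cc2ccc(OCc3ccccc3)cc2)c1Cc1ccc(OCc2ccccc2)cc1 | intermediate
23 | 1-(benzyloxy)-2,4-bis[4-(benzyloxy)benzyl]-5-(2-{5-(benzyloxy)-2-[4-(benzyloxy)benzyl]phenyl}ethyl)-3-methoxybenzene | COc1c(Cc2ccc(OCc3ccccc3)cc2)c(OCc2ccccc2)cc(CCc2cc(OCc3ccccc3)ccc2Cc2ccc(OCc3ccccc3)cc2)c1Cc1ccc(OCc2ccccc2)cc1 | intermediate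
24 | bleochrin A (achiral) | COc1c(Cc2ccc(O)cc2)c(O)cc(CCc2cc(O)ccc2Cc2ccc(O)cc2)c1Cc1ccc(O)cc1 | target

**Step count**
Total steps: 13.
Longest linear sequence: 10 steps (1, 2, 3, 4, 5, 8, 10, 11, 12, 13).

**Steps most likely to fail**

1. Step 10. The tertiary malonate carbanion may add too slowly, so that methoxide addition or propargyl-to-allenyl isomerisation consumes the ynone. The cascade may also stall before the ester on the quaternary carbon is lost.
The fallback uses known chemistry and moves the C2 benzyl group to a later C–C bond formation. It sets out from 16 and the unsubstituted malonate 17. The parent Michael–Dieckmann resorcylate synthesis (NaOMe, MeOH–THF, reflux) should give methyl 3-[4-(benzyloxy)benzyl]-2,4-dihydroxy-6-(2-{5-(benzyloxy)-2-[4-(benzyloxy)benzyl]phenyl}ethyl)benzoate F1, which aromatises by simple tautomerisation. Saponification (KOH, aq. MeOH–THF, reflux), then acidification and warming, decarboxylates the 2,4-dihydroxybenzoic acid to 2-[4-(benzyloxy)benzyl]-5-(2-{5-(benzyloxy)-2-[4-(benzyloxy)benzyl]phenyl}ethyl)benzene-1,3-diol F2. The two open positions of ring A in F2 are related by symmetry. A Friedel–Crafts benzylation of this most electron-rich ring with one equivalent of chloride 3 (ZnCl2, CH2Cl2, 0 °C) can therefore give only one mono-C-benzyl isomer, and the route is rejoined at 21.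

2. Step 11. Site selectivity between the two phenols may be poor, with competing alkylation of the flanked C3 oxygen and over-benzylation.
The fallback replaces the small alkylating agent by a bulky silyl electrophile, whose rate is far more sensitive to di-ortho substitution. From 21, TIPSCl and imidazole in DMF should give 3-[(triisopropylsilyl)oxy]-2,6-bis[4-(benzyloxy)benzyl]-5-(2-{5-(benzyloxy)-2-[4-(benzyloxy)benzyl]phenyl}ethyl)phenol F3. Methylation (MeI, K2CO3, acetone, reflux) gives {2,4-bis[4-(benzyloxy)benzyl]-5-(2-{5-(benzyloxy)-2-[4-(benzyloxy)benzyl]phenyl}ethyl)-3-methoxyphenoxy}triisopropylsilane F4. TBAF in THF releases 2,4-bis[4-(benzyloxy)benzyl]-5-(2-{5-(benzyloxy)-2-[4-(benzyloxy)benzyl]phenyl}ethyl)-3-methoxyphenol F5. Hydrogenolysis of its four benzyl ethers (H2, Pd/C) rejoins the route at 24.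

3. Step 2. Wurtz-type homocoupling may occur during zinc insertion into the electron-rich benzylic chloride, and transmetalation to the ortho-substituted arylpalladium species may be slow.
The fallback reverses the polarity of the coupling. From 2, Miyaura borylation (B2pin2, PdCl2(dppf), KOAc, dioxane, 80 °C) should give methyl 5-(benzyloxy)-2-(4,4,5,5-tetramethyl-1,3,2-dioxaborolan-2-yl)benzoate F6. Suzuki–Miyaura coupling of F6 with the benzylic chloride 3 as electrophile (Pd(PPh3)4, K2CO3, THF–H2O, 65 °C) rejoins the route at 5.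

**Further compounds**
F1 | step 10 | methyl 3-[4-(benzyloxy)benzyl]-2,4-dihydroxy-6-(2-{5-(benzyloxy)-2-[4-(benzyloxy)benzyl]phenyl}ethyl)benzoate | COC(=O)c1c(O)c(Cc2ccc(OCc3ccccc3)cc2)c(O)cc1CCc1cc(OCc2ccccc2)ccc1Cc1ccc(OCc2ccccc2)cc1
F2 | step 10 | 2-[4-(benzyloxy)benzyl]-5-(2-{5-(benzyloxy)-2-[4-(benzyloxy)benzyl]phenyl}ethyl)benzene-1,3-diol | Oc1cc(CCc2cc(OCc3ccccc3)ccc2Cc2ccc(OCc3ccccc3)cc2)cc(O)c1Cc1ccc(OCc2ccccc2)cc1
F3 | step 11 | 3-[(triisopropylsilyl)oxy]-2,6-bis[4-(benzyloxy)benzyl]-5-(2-{5-(benzyloxy)-2-[4-(benzyloxy)benzyl]phenyl}ethyl)phenol | CC(C)[Si](Oc1cc(CCc2cc(OCc3ccccc3)ccc2Cc2ccc(OCc3ccccc3)cc2)c(Cc2ccc(OCc3ccccc3)cc2)c(O)c1Cc1ccc(OCc2ccccc2)cc1)(C(C)C)C(C)C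
F4 | step 11 | {2,4-bis[4-(benzyloxy)benzyl]-5-(2-{5-(benzyloxy)-2-[4-(benzyloxy)benzyl]phenyl}ethyl)-3-methoxyphenoxy}triisopropylsilane | CC(C)[Si](Oc1cc(CCc2cc(OCc3ccccc3)ccc2Cc2ccc(OCc3ccccc3)cc2)c(Cc2ccc(OCc3ccccc3)cc2)c(OC)c1Cc1ccc(OCc2ccccc2)cc1)(C(C)C)C(C)C
F5 | step 11 | 2,4-bis[4-(benzyloxy)benzyl]-5-(2-{5-(benzyloxy)-2-[4-(benzyloxy)benzyl]phenyl}ethyl)-3-methoxyphenol | COc1c(Cc2ccc(OCc3ccccc3)cc2)c(O)cc(CCc2cc(OCc3ccccc3)ccc2Cc2ccc(OCc3ccccc3)cc2)c1Cc1ccc(OCc2ccccc2)cc1
F6 | step 2 | methyl 5-(benzyloxy)-2-(4,4,5,5-tetramethyl-1,3,2-dioxaborolan-2-yl)benzoate | COC(=O)c1cc(OCc2ccccc2)ccc1B1OC(C)(C)C(C)(C)O1
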